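**Retrosynthetic overview**

1. The target is reached from a 9α-mesyloxy 8-ketone by SN2 inversion with caesium angelate; that ketone comes from the cis-fused decal-9-one 20 (9-oxo, 8α-OPMB, 3α-senecioate).
2. Key disconnection C-5–C-10: ring B (C-5, C-6, C-7, C-8, C-9, C-10) is not closed as a six-membered ring. It grows from a cyclopentanone (C-5, C-6, C-7, C-8, C-9) when a tethered diazo carbon C-10 is inserted between C-9 and C-5; the same 1,2-shift closes ring A.
3. Enabling feature: the C-9 carbonyl of that cyclopentanone sits between the quaternary, tether-bearing C-5 (good migrating group) and the oxygen-bearing C-8 (poor migrating group). The unit C-5(Me)/C-9(O)/C-8(O)/C-7/C-6 is the carbon and oxygen pattern of cyclotene.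
4. The cyclopentanone comes from cyclotene by O-allylation and Claisen rearrangement (C-5 and C-4, chirality from (S)-pent-3-en-2-ol), alkene cleavage, Grignard addition (C-3) and cuprate addition (C-7).
5. Order of ring formation: the five-membered precursor of ring B is there from the start (cyclotene); ring A and the six-membered ring B are both formed in step 10.

Key step: step 10

Remark on the chemistry: all intermediates carry the eremophilane numbering of the target (C-14 and C-15 are the methyls on C-5 and C-4; α/β as in the target drawn with both methyls β). Enantiopure (S)-pent-3-en-2-ol is not assumed to be a catalogue chemical and is therefore taken from the racemate by resolution.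

**Route**

Step 1
Reactants: 1 (E)-pent-3-en-2-ol (racemic)
Product: 2 (S,E)-pent-3-en-2-ol
Conditions: Novozym 435 (immobilised Candida antarctica lipase B), vinyl acetate (0.6 equiv), hexane, 30 °C, stopped at about 55% conversion; separation from the (R)-acetate
Reagents that add atoms: none
Why: Lipase-catalysed kinetic resolution (enantioselective transesterification), in which this lipase acylates the (R)-alcohol much faster and should therefore leave the (S)-alcohol in high enantiomeric purity once conversion passes one half.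

Step 2
Reactants: 3 cyclotene (2-hydroxy-3-methylcyclopent-2-en-1-one); 2 (S,E)-pent-3-en-2-ol
Product: 4 3-methyl-2-{[(2R,3E)-pent-3-en-2-yl]oxy}cyclopent-2-en-1-one
Conditions: PPh3, DIAD, THF, 0 °C → rt
Reagents that add atoms: none
Why: Mitsunobu etherification of the acidic enol OH of the diosphenol, which should alkylate on oxygen with SN2 inversion at the allylic carbinol carbon and so give the (R)-configured ether.

Step 3
Reactants: 4 3-methyl-2-{[(2R,3E)-pent-3-en-2-yl]oxy}cyclopent-2-en-1-one
Product: 5 (5R)-2-hydroxy-5-methyl-5-[(2S,3E)-pent-3-en-2-yl]cyclopent-2-en-1-one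
Conditions: Eu(fod)3 (10 mol %), CHCl3, 60 °C (thermal alternative: toluene, 130 °C, sealed tube)
Reagents that add atoms: none
Why: Claisen [3,3]-sigmatropic rearrangement of a diosphenol allyl ether through a chair transition state with the carbinol methyl equatorial, which should transfer the ether stereocentre to the quaternary C-5 and to C-4 (the E-crotyl terminus gives the cis-4,5-dimethyl relationship of the target), leave an E-propenyl group, and end with enolisation of the 1,2-dione toward its CH2 side.

Step 4
Reactants: 5 (5R)-2-hydroxy-5-methyl-5-[(2S,3E)-pent-3-en-2-yl]cyclopent-2-en-1-one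
Product: 6 (5R)-2-[(4-methoxybenzyl)oxy]-5-methyl-5-[(2S,3E)-pent-3-en-2-yl]cyclopent-2-en-1-one
Conditions: 4-methoxybenzyl chloride, K2CO3, NaI (cat.), acetone, 50 °C
Reagents that add atoms: 4-methoxybenzyl chloride, COc1ccc(CCl)cc1
Why: Williamson O-alkylation of the enol oxygen, the only acidic site, which should give the 2-alkoxy enone without touching a stereocentre.

Step 5
Reactants: 6 (5R)-2-[(4-methoxybenzyl)oxy]-5-methyl-5-[(2S,3E)-pent-3-en-2-yl]cyclopent-2-en-1-one
Product: 9 (2R)-2-{(1R)-3-[(4-methoxybenzyl)oxy]-1-methyl-2-oxocyclopent-3-en-1-yl}propanal, via trans-epoxide 7 (not isolated), via diol 8 (not isolated)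
Conditions: mCPBA, CH2Cl2, 0 °C; then H5IO6, THF/H2O, 0 °C → rt
Reagents that add atoms: 3-chloroperoxybenzoic acid, OOC(=O)c1cccc(Cl)c1; water, O
Why: Peracid epoxidation should be chemoselective for the isolated E-alkene (the ring alkene is deactivated by the conjugated ketone), and periodic acid cleavage of the epoxide through its diol should then give the α-methyl aldehyde under weakly acidic conditions that leave C-4 unepimerised.

Step 6
Reactants: 9 (2R)-2-{(1R)-3-[(4-methoxybenzyl)oxy]-1-methyl-2-oxocyclopent-3-en-1-yl}propanal; 10 [2-(1,3-dioxolan-2-yl)ethyl]magnesium bromide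
Product: 11 (5R)-5-[(2R,3R)-5-(1,3-dioxolan-2-yl)-3-hydroxypentan-2-yl]-2-[(4-methoxybenzyl)oxy]-5-methylcyclopent-2-en-1-one
Conditions: THF, −78 °C; aq. NH4Cl quench
Reagents that add atoms: none
Why: Grignard addition to the aldehyde in preference to the hindered conjugated ketone, with Felkin–Anh 1,2-induction in which the nucleophile enters anti to the quaternary C-5 substituent and should set C-3 in the 3,4-syn sense that becomes the 3α-oxygen trans to the C-4 methyl on ring A.

Step 7
Reactants: 11 (5R)-5-[(2R,3R)-5-(1,3-dioxolan-2-yl)-3-hydroxypentan-2-yl]-2-[(4-methoxybenzyl)oxy]-5-methylcyclopent-2-en-1-one; 12 3-methylbut-2-enoyl chloride (senecioyl chloride)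
Product: 13 (2R,3R)-5-(1,3-dioxolan-2-yl)-2-{(1R)-3-[(4-methoxybenzyl)oxy]-1-methyl-2-oxocyclopent-3-en-1-yl}pentan-3-yl 3-methylbut-2-enoate
Conditions: pyridine, DMAP (cat.), CH2Cl2, 0 °C → rt
Reagents that add atoms: none
Why: Acylation of the secondary alcohol by an acid chloride under pyridine/DMAP catalysis, which should install the senecioate with retention at C-3 and without deconjugation of the acyl group.

Step 8
Reactants: 13 (2R,3R)-5-(1,3-dioxolan-2-yl)-2-{(1R)-3-[(4-methoxybenzyl)oxy]-1-methyl-2-oxocyclopent-3-en-1-yl}pentan-3-yl 3-methylbut-2-enoate; 14 isopropenylmagnesium bromide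
Product: 16 (2R,3R)-5-(1,3-dioxolan-2-yl)-2-[(1R,3R,4R)-3-[(4-methoxybenzyl)oxy]-1-methyl-2-oxo-4-(prop-1-en-2-yl)cyclopentyl]pentan-3-yl 3-methylbut-2-enoate, via silyl enol ether 15 (not isolated)
Conditions: CuBr·SMe2 (20 mol %), Me3SiCl, THF, −78 °C; then 10% aq. citric acid, 0 °C
Reagents that add atoms: chlorotrimethylsilane, C[Si](C)(C)Cl (its atoms stay only in intermediate 15)
Why: Copper-catalysed, chlorosilane-accelerated conjugate addition of the Grignard reagent to C-7 of the 2-alkoxy enone should occur anti to the bulky C-5 side chain (isopropenyl cis to the C-5 methyl), and protonation of the silyl enol ether at C-8 should give the more stable trans arrangement of the 8-alkoxy and isopropenyl groups, while the β,β-disubstituted senecioate should not react.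

Step 9
Reactants: 16 (2R,3R)-5-(1,3-dioxolan-2-yl)-2-[(1R,3R,4R)-3-[(4-methoxybenzyl)oxy]-1-methyl-2-oxo-4-(prop-1-en-2-yl)cyclopentyl]pentan-3-yl 3-methylbut-2-enoate
Product: 18 N-tosylhydrazone of the C-10 aldehyde, via keto aldehyde 17 (not isolated)
Conditions: TsNHNH2 (1.05 equiv), PPTS (10 mol %), THF/H2O 5:1, 45 °C
Reagents that add atoms: 4-methylbenzenesulfonohydrazide, Cc1ccc(cc1)S(=O)(=O)NN
Why: Acid-catalysed acetal hydrolysis with immediate condensation of the freed aldehyde with the sulfonyl hydrazide (hydrazone formation), which should occur only at the unhindered aldehyde and not at the α-quaternary ketone, and creates no stereocentre.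

Step 10
Reactants: 18 N-tosylhydrazone of the C-10 aldehyde
Product: 20 8α-[(4-methoxybenzyl)oxy]-9-oxo-10βH-eremophil-11-en-3α-yl 3-methylbut-2-enoate, via diazoalkane 19 (not isolated)
Conditions: NaH (1.05 equiv), THF, 0 °C; then BnEt3NCl (10 mol %), 1,4-dioxane (0.01 M), 85 °C
Reagents that add atoms: none
Why: Proposed new method: thermolysis of the tosylhydrazone sodium salt (Bamford–Stevens conditions) should release the non-stabilised diazoalkane 19, whose nucleophilic carbon C-10 adds to the C-9 ketone (7-exo-trig) to give a diazonium alkoxide; loss of N2 with 1,2-shift of the antiperiplanar C-9–C-5 bond then inserts C-10 between C-9 and C-5, so that the cyclopentanone becomes the cyclohexanone ring B (one-carbon ring expansion) while the seven-membered betaine ring contracts to the six-membered ring A in the same event. The closest known reaction types are the homologation of cyclic ketones by diazoalkanes (Tiffeneau–Demjanov-type ring expansion, including diazoalkanes made in situ from sulfonylhydrazones) and the intramolecular Schmidt reaction of ω-azidoalkyl ketones, the nitrogen analogue, in which the tether-bearing α-carbon likewise migrates to give the fused bicycle. The selectivity needed is migration of C-5 and not of C-8; it should be secured by the higher migratory aptitude of the electron-rich quaternary C-5 over the oxygen-bearing C-8 and by the tether, which holds the C-9–C-5 bond anti to the departing N2, and C-5 migrates with retention so that the Claisen-derived quaternary centre is carried over unchanged. The new stereocentre C-10 is α to the new ketone and should equilibrate under the basic conditions to the cis-fused decalin, the only ring fusion in which the C-5 methyl is equatorial on ring B so that the 7β-isopropenyl and 8α-alkoxy groups are both equatorial; C-8 equilibrates in the same way. Collapse of the betaine to an epoxide and carbene-type 1,2-hydrogen shift of the diazoalkane are the expected competing reactions.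

Step 11
Reactants: 20 8α-[(4-methoxybenzyl)oxy]-9-oxo-10βH-eremophil-11-en-3α-yl 3-methylbut-2-enoate
Product: 21 9α-hydroxy-8α-[(4-methoxybenzyl)oxy]-10βH-eremophil-11-en-3α-yl 3-methylbut-2-enoate
Conditions: LiBH(s-Bu)3 (L-Selectride), THF, −78 °C; aqueous work-up
Reagents that add atoms: none
Why: Hydride reduction with a bulky trialkylborohydride should attack the C-9 ketone of the cis-decalin from the open convex β-face (the α-face is shielded by the axial C-5–C-4 bond of ring A) and so give the axial 9α-alcohol, the β,β-disubstituted senecioate being inert to this reagent at −78 °C.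

Step 12
Reactants: 21 9α-hydroxy-8α-[(4-methoxybenzyl)oxy]-10βH-eremophil-11-en-3α-yl 3-methylbut-2-enoate
Product: 22 9α-(methanesulfonyloxy)-8α-[(4-methoxybenzyl)oxy]-10βH-eremophil-11-en-3α-yl 3-methylbut-2-enoate
Conditions: MsCl, Et3N, CH2Cl2, 0 °C
Reagents that add atoms: methanesulfonyl chloride, CS(=O)(=O)Cl
Why: Sulfonylation of the hindered secondary alcohol through the small sulfene electrophile, which should give the axial 9α-mesylate with retention.

Step 13
Reactants: 22 9α-(methanesulfonyloxy)-8α-[(4-methoxybenzyl)oxy]-10βH-eremophil-11-en-3α-yl 3-methylbut-2-enoate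
Product: 23 8α-hydroxy-9α-(methanesulfonyloxy)-10βH-eremophil-11-en-3α-yl 3-methylbut-2-enoate
Conditions: DDQ, CH2Cl2/pH 7 phosphate buffer 10:1, 0 °C → rt
Reagents that add atoms: none
Why: Oxidative cleavage of the 4-methoxybenzyl ether by DDQ under buffered conditions, which should free the 8-hydroxyl without affecting the senecioate, the mesylate or the isopropenyl group (the cis hydroxy mesylate cannot close to an epoxide).

Step 14
Reactants: 23 8α-hydroxy-9α-(methanesulfonyloxy)-10βH-eremophil-11-en-3α-yl 3-methylbut-2-enoate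
Product: 24 9α-(methanesulfonyloxy)-8-oxo-10βH-eremophil-11-en-3α-yl 3-methylbut-2-enoate
Conditions: Dess–Martin periodinane, CH2Cl2, 0 °C → rt
Reagents that add atoms: none
Why: Dess–Martin oxidation of the secondary 8-alcohol under near-neutral conditions, which removes the C-8 stereocentre and should leave the β,γ-unsaturated ketone unconjugated.

Step 15
Reactants: 24 9α-(methanesulfonyloxy)-8-oxo-10βH-eremophil-11-en-3α-yl 3-methylbut-2-enoate; 25 angelic acid ((Z)-2-methylbut-2-enoic acid)
Product: 26 9β-angeloyloxy-3α-senecioyloxy-10βH-eremophil-11-en-8-one (CNP0164025.2)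
Conditions: Cs2CO3 (0.75 equiv), 25 (1.5 equiv), DMF, rt
Reagents that add atoms: none
Why: SN2 displacement of the axial α-keto mesylate by caesium angelate with inversion (the C–O bond is aligned with the carbonyl π system and the carboxylate enters from the convex β-face) should give the equatorial 9β-angelate without Z/E isomerisation, because the carboxylate and not an activated acyl derivative is used, and the product is the all-equatorial, thermodynamically preferred isomer at C-9 and C-7.

**Compound list**

1 | (E)-pent-3-en-2-ol (racemic) | C/C=C/C(C)O | starting material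
2 | (S,E)-pent-3-en-2-ol | C/C=C/[C@H](C)O | intermediate
3 | cyclotene (2-hydroxy-3-methylcyclopent-2-en-1-one) | CC1=C(O)C(=O)CC1 | starting material
4 | 3-methyl-2-{[(2R,3E)-pent-3-en-2-yl]oxy}cyclopent-2-en-1-one | CC1=C(O[C@H](C)/C=C/C)C(=O)CC1 | intermediate
5 | (5R)-2-hydroxy-5-methyl-5-[(2S,3E)-pent-3-en-2-yl]cyclopent-2-en-1-one | C/C=C/[C@H](C)[C@@]1(C)CC=C(O)C1=O | intermediate
6 | (5R)-2-[(4-methoxybenzyl)oxy]-5-methyl-5-[(2S,3E)-pent-3-en-2-yl]cyclopent-2-en-1-one | C/C=C/[C@H](C)[C@@]1(C)CC=C(OCc2ccc(OC)cc2)C1=O | intermediate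
7 | trans-epoxide of the side-chain alkene of 6 (both oxirane diastereomers; not isolated) | CC1OC1[C@H](C)[C@@]2(C)CC=C(OCc3ccc(OC)cc3)C2=O | intermediate
8 | side-chain 2,3-diol from 7 (both diastereomers; not isolated) | CC(O)C(O)[C@H](C)[C@@]1(C)CC=C(OCc2ccc(OC)cc2)C1=O | intermediate
9 | (2R)-2-{(1R)-3-[(4-methoxybenzyl)oxy]-1-methyl-2-oxocyclopent-3-en-1-yl}propanal | O=C[C@H](C)[C@@]1(C)CC=C(OCc2ccc(OC)cc2)C1=O | intermediate
10 | [2-(1,3-dioxolan-2-yl)ethyl]magnesium bromide | Br[Mg]CCC1OCCO1 | starting material
11 | (5R)-5-[(2R,3R)-5-(1,3-dioxolan-2-yl)-3-hydroxypentan-2-yl]-2-[(4-methoxybenzyl)oxy]-5-methylcyclopent-2-en-1-one | O1CCOC1CC[C@@H](O)[C@H](C)[C@@]1(C)CC=C(OCc2ccc(OC)cc2)C1=O | intermediate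
12 | 3-methylbut-2-enoyl chloride (senecioyl chloride) | CC(C)=CC(=O)Cl | starting material
13 | (2R,3R)-5-(1,3-dioxolan-2-yl)-2-{(1R)-3-[(4-methoxybenzyl)oxy]-1-methyl-2-oxocyclopent-3-en-1-yl}pentan-3-yl 3-methylbut-2-enoate | O1CCOC1CC[C@@H](OC(=O)C=C(C)C)[C@H](C)[C@@]1(C)CC=C(OCc2ccc(OC)cc2)C1=O | intermediate
14 | isopropenylmagnesium bromide | CC(=C)[Mg]Br | starting material
15 | trimethylsilyl enol ether of 16 (not isolated) | O1CCOC1CC[C@@H](OC(=O)C=C(C)C)[C@H](C)[C@@]1(C)C[C@H](C(C)=C)C(OCc2ccc(OC)cc2)=C1O[Si](C)(C)C | intermediate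
16 | (2R,3R)-5-(1,3-dioxolan-2-yl)-2-[(1R,3R,4R)-3-[(4-methoxybenzyl)oxy]-1-methyl-2-oxo-4-(prop-1-en-2-yl)cyclopentyl]pentan-3-yl 3-methylbut-2-enoate (isopropenyl cis to the ring methyl; alkoxy trans to isopropenyl) | O1CCOC1CC[C@@H](OC(=O)C=C(C)C)[C@H](C)[C@@]1(C)C[C@H](C(C)=C)[C@@H](OCc2ccc(OC)cc2)C1=O | intermediate
17 | keto aldehyde: 16 with the dioxolane replaced by CHO (C-10 aldehyde) | O=CCC[C@@H](OC(=O)C=C(C)C)[C@H](C)[C@@]1(C)C[C@H](C(C)=C)[C@@H](OCc2ccc(OC)cc2)C1=O | intermediate
18 | N-tosylhydrazone of the C-10 aldehyde 17 | Cc1ccc(cc1)S(=O)(=O)N/N=C/CC[C@@H](OC(=O)C=C(C)C)[C@H](C)[C@@]1(C)C[C@H](C(C)=C)[C@@H](OCc2ccc(OC)cc2)C1=O | intermediate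
19 | C-10 diazoalkane from 18 (not isolated) | [N-]=[N+]=CCC[C@@H](OC(=O)C=C(C)C)[C@H](C)[C@@]1(C)C[C@H](C(C)=C)[C@@H](OCc2ccc(OC)cc2)C1=O | intermediate
20 | 8α-[(4-methoxybenzyl)oxy]-9-oxo-10βH-eremophil-11-en-3α-yl 3-methylbut-2-enoate | C=C(C)[C@H]1C[C@@]2(C)[C@H](CC[C@@H](OC(=O)C=C(C)C)[C@@H]2C)C(=O)[C@@H]1OCc1ccc(OC)cc1 | intermediate
21 | 9α-hydroxy-8α-[(4-methoxybenzyl)oxy]-10βH-eremophil-11-en-3α-yl 3-methylbut-2-enoate | C=C(C)[C@H]1C[C@@]2(C)[C@H](CC[C@@H](OC(=O)C=C(C)C)[C@@H]2C)[C@H](O)[C@@H]1OCc1ccc(OC)cc1 | intermediate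
22 | 9α-(methanesulfonyloxy)-8α-[(4-methoxybenzyl)oxy]-10βH-eremophil-11-en-3α-yl 3-methylbut-2-enoate | C=C(C)[C@H]1C[C@@]2(C)[C@H](CC[C@@H](OC(=O)C=C(C)C)[C@@H]2C)[C@H](OS(C)(=O)=O)[C@@H]1OCc1ccc(OC)cc1 | intermediate
23 | 8α-hydroxy-9α-(methanesulfonyloxy)-10βH-eremophil-11-en-3α-yl 3-methylbut-2-enoate | C=C(C)[C@H]1C[C@@]2(C)[C@H](CC[C@@H](OC(=O)C=C(C)C)[C@@H]2C)[C@H](OS(C)(=O)=O)[C@@H]1O | intermediate
24 | 9α-(methanesulfonyloxy)-8-oxo-10βH-eremophil-11-en-3α-yl 3-methylbut-2-enoate | C=C(C)[C@H]1C[C@@]2(C)[C@H](CC[C@@H](OC(=O)C=C(C)C)[C@@H]2C)[C@H](OS(C)(=O)=O)C1=O | intermediate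
25 | angelic acid ((Z)-2-methylbut-2-enoic acid) | C/C=C(/C)C(=O)O | starting material
26 | 9β-angeloyloxy-3α-senecioyloxy-10βH-eremophil-11-en-8-one (CNP0164025.2) | C=C(C)[C@H]1C[C@@]2(C)[C@H](CC[C@@H](OC(=O)C=C(C)C)[C@@H]2C)[C@@H](OC(=O)/C(C)=C\C)C1=O | target

**Step count and risks**

Total step count: 15. Longest linear sequence: 15 steps (1 → 26).

Steps most likely to fail:

- **Step 10 (Proposed new method).** The diazonium alkoxide may collapse to the epoxide, C-8 may migrate instead of C-5, or the diazoalkane may lose nitrogen (carbene-type 1,2-hydrogen shift) before it reaches the hindered ketone. The fallback uses known chemistry, sets out from 16 and comes back at 20. Hydrolysis of the dioxolane (PPTS, acetone/water) would give the keto aldehyde 17, now isolated. SmI2, t-BuOH, THF, −78 °C would close the seven-membered ring by aldehyde–ketone pinacol coupling (the two carbonyl carbons C-9 and C-10 are joined through the ketyl of the aldehyde) to the cis-fused cis-9,10-diol F1. MsCl/pyridine would sulfonylate only the secondary C-10 hydroxyl to give the hydroxy mesylate F2. AlEt3 in CH2Cl2 at −78 °C would then trigger the semipinacol 1,2-shift of C-5 from C-9 to C-10 (ring B five to six, the other ring seven to six), and brief DBU treatment would equilibrate C-10 to the cis-fused ketone 20.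

- **Step 15.** Elimination of methanesulfonic acid across C-9/C-10 (the mesylate and H-10 are trans-diaxial), or enolisation toward C-7 with migration of the isopropenyl double bond into conjugation, may outrun substitution. The fallback sets out from 21 and comes back at 26. Mitsunobu esterification of the axial 9α-alcohol with angelic acid 25 (PPh3, DIAD, toluene, 0 °C) would invert C-9 at the alcohol stage and give the 9β-angelate F3. DDQ would remove the 4-methoxybenzyl group to give the 8α-alcohol F4, and Dess–Martin oxidation would give 26.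

- **Step 2.** Partial SN2′ attack or ion-pair return during the allylic Mitsunobu reaction would erode the enantiomeric purity that step 3 transfers to C-5 and C-4. The fallback sets out from 1 (with 3) and comes back at 4, replacing steps 1 and 2. Racemic 1 would be converted with methyl chloroformate/pyridine into the methyl carbonate F5. Pd2(dba)3·CHCl3 (zerovalent palladium) with an enantiopure C2-symmetric trans-1,2-diaminocyclohexane bis(2-diphenylphosphinobenzamide) ligand would couple F5 with 3 in CH2Cl2. Both enantiomers of F5 ionise to the same symmetric 1,3-dimethylallyl palladium complex, and the ligand decides which allyl terminus the enol oxygen attacks (asymmetric allylic etherification with deracemisation). The ligand antipode that delivers the (R)-ether 4 would be fixed in a test run.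

Further compounds
F1 | step 10 | cis-fused bicyclo[5.3.0]decane cis-9,10-diol (eremophilane numbering: 9-OH tertiary and cis to the C-5 methyl; 10-OH secondary; 8α-OPMB; 3α-senecioate) | C=C(C)[C@H]1C[C@]2(C)[C@@H](C)[C@H](OC(=O)C=C(C)C)CC[C@@H](O)[C@]2(O)[C@@H]1OCc1ccc(OC)cc1
F2 | step 10 | C-10 methanesulfonate of diol F1 | C=C(C)[C@H]1C[C@]2(C)[C@@H](C)[C@H](OC(=O)C=C(C)C)CC[C@@H](OS(C)(=O)=O)[C@]2(O)[C@@H]1OCc1ccc(OC)cc1
F3 | step 15 | 9β-angeloyloxy-8α-[(4-methoxybenzyl)oxy]-10βH-eremophil-11-en-3α-yl 3-methylbut-2-enoate | C=C(C)[C@H]1C[C@@]2(C)[C@H](CC[C@@H](OC(=O)C=C(C)C)[C@@H]2C)[C@@H](OC(=O)/C(C)=C\C)[C@@H]1OCc1ccc(OC)cc1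
F4 | step 15 | 9β-angeloyloxy-8α-hydroxy-10βH-eremophil-11-en-3α-yl 3-methylbut-2-enoate | C=C(C)[C@H]1C[C@@]2(C)[C@H](CC[C@@H](OC(=O)C=C(C)C)[C@@H]2C)[C@@H](OC(=O)/C(C)=C\C)[C@@H]1O
F5 | step 2 | methyl (E)-pent-3-en-2-yl carbonate (racemic) | C/C=C/C(C)OC(=O)OC
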